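At the first reading each of the three runs had lost more starting material than it had turned into product , and I read that gap as catalyst dying: at its last reading the beta run lacked 2.00% of its charge against a loading of 2.6 mol%.

| setting | epsilon | theta | beta | flask |
|---|---|---|---|---|
| starting material | 0.0094 M | 0.021 M | 0.014 M | 0.014 M |
| gas phase | 0.80 mM (held) | 0.80 mM (held) | 0.80 mM (held) | 0.80 mM (held) |
| free catalyst | 5.2 mol% | 5.2 mol% | 2.6 mol% | 5.2 mol% |
| remark | run made earlier | run made earlier | run made earlier |  |
| time |  |  |  | 25 min |

| run | time / min | product / % | starting material / % |
|---|---|---|---|
| epsilon | 1.50 | 4.6 | 94.8 |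
| epsilon | 2.50 | 8.4 | 90.0 |
| epsilon | 4.00 | 12.1 | 85.1 |
| epsilon | 8.00 | 22.6 | 74.9 |
| epsilon | 12.0 | 28.0 | 67.9 |
| epsilon | 20.0 | 34.1 | 62.0 |
| theta | 1.33 | 4.6 | 93.3 |
| theta | 4.00 | 12.6 | 84.3 |
| theta | 8.00 | 18.5 | 77.4 |
| theta | 10.0 | 19.4 | 75.2 |
| theta | 15.0 | 21.8 | 73.4 |
| theta | 20.0 | 22.2 | 73.5 |
| beta | 2.00 | 4.4 | 95.1 |
| beta | 5.00 | 9.5 | 87.9 |
| beta | 10.0 | 15.0 | 82.1 |
| beta | 15.0 | 17.6 | 79.9 |
| beta | 20.0 | 17.9 | 80.1 |

(each reading ± 0.5 percentage points)

- at the start none of the gas is dissolved
- the numbers in the tables scatter with a standard deviation of 0.5 percentage points
- steps under discussion: starting material + free catalyst -> spent catalyst; dissolved gas + free catalyst <-> idle complex; dissolved gas -> decomposed reagent; gas phase <-> dissolved gas; starting material + dissolved gas + free catalyst -> free catalyst + product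

- oak: doubling the amount of free catalyst, all else as stated
- alder: doubling the transfer coefficient of the gas phase, all else as stated
- larch: doubling the saturation concentration of gas phase, all else as stated

1. amount of product at 25 min, in percent of the starting material charged
2. the change that raises the amount of product at 25 min, in percent of the starting material charged most ("none" if none brings more than 2 percentage points) (oak / alder / larch / none)
3. amount of product at 25 min, in percent of the starting material charged, after larch

The flask looks nearly the same as the beta run: equal [starting material], twice the loading. In the steps under discussion, catalyst dies at a rate proportional to [starting material][free catalyst] and turns over at one proportional to [starting material][dissolved gas][free catalyst]. So I followed the fraction of catalyst left, not the product made. That fraction falls at a rate proportional to [starting material], equal at the start in both, and the beta readings stood flat from 15.0 min to 20.0 min, so I took the flask as finished by 25 min.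

Product then equals loading times the ratio of those rates, which varies with [dissolved gas]. Beta's last reading gave 6.88 and theta's 4.27. Gas enters in proportion to its deficit below saturation and leaves at the turnover rate, proportional to [starting material][dissolved gas][free catalyst], so I took the reciprocal of that ratio as linear in [starting material][free catalyst]. On that scale the flask stands 28.6% of the way from beta to theta, which gave a turnover yield, product made per catalyst lost, of 5.86. That means 30.5% of product, less than the 35.8% that beta's yield would give, because on my reckoning the flask draws harder on the gas than the beta run.

On that line alder brings the flask's gas deficit to beta's level, so I reckoned about that 35.8%. Oak gave me 46.9%. Larch scales [dissolved gas] at every point, giving 60.9%, the most of the three.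

The forecast gave 30.5%, chose larch and put that change at 55%, below my figure, holding that “Product per dead catalyst is proportional to dissolved gas”.

The flask gave 31.0%, and larch was best, reaching 60.7%.

    starting material + free catalyst → spent catalyst (k = 20.0 /M/min)
    dissolved gas + free catalyst ⇌ idle complex, settled at all times (K = 480 /M)
    dissolved gas → decomposed reagent (k = 0.00710 /min)
    gas phase ⇌ dissolved gas, rate k4*(csat - [dissolved gas]) (kL = 1.50 /min)
    starting material + dissolved gas + free catalyst → free catalyst + product (k = 2.60 × 10⁵ /M²/min)

At 25.0 min the flask held 98.0% of its catalyst as spent catalyst, which makes the turnover yield 6.08 against my 5.86. A neighbour flask with 0.0084 M of starting material at the same loading had 89.8% spent. The same line gave it a yield of 7.24, hence 33.8% of product, and it made 36.5%.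

All runs were computed from invented constants.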